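**Plan**

1. Retrosynthetic cuts, in order: C3–H (back to a C3 allyl ester), C4–C4a of ring C, O1–C2, C2–C3 (formaldehyde), C3–C1' (aryl–malonate bond), and the pyran ring of the chromene on ring B.
2. Forward: the chromene ring is fused to ring B first (steps 1–2), the chain C1'–C3(CO2allyl)2–C2–O1–ring A is joined piece by piece (steps 3–5), ring C closes (step 6), and C3 is set last (step 7).
3. Enabling feature: in ring A, C4a lies between O1 and the free 5-hydroxyl, and the target holds the six-membered chelate O5–H···O=C4. The same chelate with magnesium in place of hydrogen should carry the future C4 carbonyl onto C4a and nowhere else.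
4. C3 is benzylic, alpha to the C4 ketone and beta to the ring A aryloxy group. It is carried as a quaternary diallyl malonate carbon that cannot epimerise, form a ketene or expel the aryloxide; one ester becomes C4, the other is a helper that leaves in step 7.
5. Stereochemistry: the only stereocentre (C3, S) comes from a palladium-catalysed decarboxylative asymmetric protonation under a chiral phosphinooxazoline, as the final, neutral step. No acid is used anywhere, for the sake of the chromene.

Key step: step 6

Assumption: with the (R)-ligand and Meldrum's acid as proton donor the protonation in step 7 is taken to give the (3S) ketone; if the sense of induction is the reverse, the (S)-ligand is used and nothing else changes.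

**Route**

Step 1
Reactants: 1 4-bromo-3-methoxyphenol; 2 3-chloro-3-methylbut-1-yne
Product: 3 1-bromo-2-methoxy-4-[(2-methylbut-3-yn-2-yl)oxy]benzene
Conditions: K2CO3, KI, CuI (cat.), acetone, 60 °C
Reagents that add atoms: none
Why: Copper-assisted O-alkylation of the phenoxide by the tertiary propargylic chloride is the standard entry to aryl 1,1-dimethylpropargyl ethers.

Step 2
Reactants: 3 1-bromo-2-methoxy-4-[(2-methylbut-3-yn-2-yl)oxy]benzene
Product: 5 6-bromo-7-methoxy-2,2-dimethyl-2H-chromene, via ortho-allenylphenol 4 (not isolated)
Conditions: o-xylene, 140 °C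
Reagents that add atoms: none
Why: Aromatic propargyl Claisen rearrangement to 4, then 1,5-hydrogen shift and 6π oxa-electrocyclisation close the 2,2-dimethylpyran ring, and the free ortho position para to the methoxy group should be preferred because the position between the two oxygens is shielded by the methoxy methyl that the neighbouring bromine turns toward it.

Step 3
Reactants: 5 6-bromo-7-methoxy-2,2-dimethyl-2H-chromene; 6 diallyl malonate
Product: 7 diallyl 2-(7-methoxy-2,2-dimethyl-2H-chromen-6-yl)malonate
Conditions: CuI (10 mol %), L-proline (20 mol %), Cs2CO3, DMSO, 60 °C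
Reagents that add atoms: none
Why: Ullmann-type copper-catalysed C-arylation of the malonate anion by the aryl bromide, accelerated by the amino acid ligand, should give the arylmalonate, and copper is chosen over palladium so that the allyl esters are not ionised.

Step 4
Reactants: 7 diallyl 2-(7-methoxy-2,2-dimethyl-2H-chromen-6-yl)malonate
Product: 8 diallyl 2-(hydroxymethyl)-2-(7-methoxy-2,2-dimethyl-2H-chromen-6-yl)malonate
Conditions: 37 % aq. CH2O, KHCO3 (cat.), THF, rt
Reagents that add atoms: formaldehyde, C=O
Why: Base-catalysed aldol addition (hydroxymethylation) of the acidic arylmalonate C–H to formaldehyde builds the quaternary carbon, which is not a stereocentre because the two esters are identical.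

Step 5
Reactants: 8 diallyl 2-(hydroxymethyl)-2-(7-methoxy-2,2-dimethyl-2H-chromen-6-yl)malonate; 9 5-methoxyresorcinol
Product: 10 diallyl 2-[(3-hydroxy-5-methoxyphenoxy)methyl]-2-(7-methoxy-2,2-dimethyl-2H-chromen-6-yl)malonate
Conditions: 9 (3 equiv), PPh3, DIAD, THF, 0 to 50 °C
Reagents that add atoms: none
Why: Mitsunobu etherification, in which the phenoxide displaces the oxyphosphonium of the primary alcohol by SN2, should give the mono-ether because the two hydroxyls of the diol are equivalent and it is used in excess, and the quaternary neighbour, having no hydrogen, rules out elimination.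

Step 6
Reactants: 10 diallyl 2-[(3-hydroxy-5-methoxyphenoxy)methyl]-2-(7-methoxy-2,2-dimethyl-2H-chromen-6-yl)malonate
Product: 12 allyl (±)-5-hydroxy-7-methoxy-3-(7-methoxy-2,2-dimethyl-2H-chromen-6-yl)-4-oxochromane-3-carboxylate, via chloromagnesium phenoxide 11 (not isolated)
Conditions: MgCl2 (2 equiv), Et3N (3 equiv), MeCN, 80 °C; then aq. NH4Cl
Reagents that add atoms: none
Why: Proposed new method: MgCl2 and Et3N turn the free phenol into the chloromagnesium phenoxide 11, in which divalent magnesium bridges the phenoxide oxygen and the carbonyl oxygen of one allyl ester, so that the electron-rich ortho carbon between the two ring oxygens adds to that activated carbonyl, allyl oxide leaves and the dienone tautomerises to the magnesium chelate of the ortho-hydroxyaryl ketone (an intramolecular Claisen-type C-acylation of a phenoxide). The closest known reaction types are the ortho-specific formylation, acylation and carboxylation of magnesium phenoxides by formaldehyde, acyl chlorides and magnesium methyl carbonate through the same six-membered chelate, and the Dieckmann condensation; an ester as acyl donor toward a phenoxide carbon is the new element, argued from the high carbon nucleophilicity of phloroglucinol-type phenoxides, the activation of the geminal diester and the six-membered transition state. Ring C closes in the 6-exo-trig mode. C3 becomes a stereocentre because one of two enantiotopic esters is used, but it forms as a racemate on purpose and is erased in step 7. The step needs carbon rather than oxygen acylation and the ortho rather than the para carbon: an intramolecular O-acylation would require a strained eight-membered meta-bridged lactone, and the magnesium chelate is possible only at the ortho carbon, which also leaves the 5-hydroxyl free and the 7-methoxy group in place. The quaternary C3 has no hydrogen, so neither ketene formation nor beta-elimination of the aryloxide can compete, and the acid-labile chromene never meets an acid.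

Step 7
Reactants: 12 allyl (±)-5-hydroxy-7-methoxy-3-(7-methoxy-2,2-dimethyl-2H-chromen-6-yl)-4-oxochromane-3-carboxylate
Product: 13 (3S)-5-hydroxy-7-methoxy-3-(7-methoxy-2,2-dimethyl-2H-chromen-6-yl)chroman-4-one
Conditions: Pd2(dba)3 (5 mol %), (R)-(CF3)3-t-BuPHOX (12.5 mol %), Meldrum's acid (2.5 equiv), 1,4-dioxane, 40 °C
Reagents that add atoms: none
Why: In this decarboxylative asymmetric protonation, a reaction type established for allyl 3-aryl-4-oxochromane-3-carboxylates, zerovalent palladium ionises the allyl ester, loss of CO2 gives an enolate held by the chiral palladium phosphinooxazoline fragment, and Meldrum's acid protonates one face of C3 and takes up the allyl group, so that the racemic quaternary centre is erased and the (S) centre is set under neutral conditions as the last operation.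

**Compound list**

1 | 4-bromo-3-methoxyphenol | COc1cc(O)ccc1Br | starting material
2 | 3-chloro-3-methylbut-1-yne | CC(C)(Cl)C#C | starting material
3 | 1-bromo-2-methoxy-4-[(2-methylbut-3-yn-2-yl)oxy]benzene | COc1cc(OC(C)(C)C#C)ccc1Br | intermediate
4 | 4-bromo-5-methoxy-2-(3-methylbuta-1,2-dien-1-yl)phenol | COc1cc(O)c(C=C=C(C)C)cc1Br | intermediate
5 | 6-bromo-7-methoxy-2,2-dimethyl-2H-chromene | COc1cc2OC(C)(C)C=Cc2cc1Br | intermediate
6 | diallyl malonate | C=CCOC(=O)CC(=O)OCC=C | starting material
7 | diallyl 2-(7-methoxy-2,2-dimethyl-2H-chromen-6-yl)malonate | C=CCOC(=O)C(C(=O)OCC=C)c1cc2C=CC(C)(C)Oc2cc1OC | intermediate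
8 | diallyl 2-(hydroxymethyl)-2-(7-methoxy-2,2-dimethyl-2H-chromen-6-yl)malonate | C=CCOC(=O)C(CO)(C(=O)OCC=C)c1cc2C=CC(C)(C)Oc2cc1OC | intermediate
9 | 5-methoxyresorcinol (5-methoxybenzene-1,3-diol) | COc1cc(O)cc(O)c1 | starting material
10 | diallyl 2-[(3-hydroxy-5-methoxyphenoxy)methyl]-2-(7-methoxy-2,2-dimethyl-2H-chromen-6-yl)malonate | C=CCOC(=O)C(COc1cc(O)cc(OC)c1)(C(=O)OCC=C)c1cc2C=CC(C)(C)Oc2cc1OC | intermediate
11 | chloromagnesium phenoxide of 10 | C=CCOC(=O)C(COc1cc(O[Mg]Cl)cc(OC)c1)(C(=O)OCC=C)c1cc2C=CC(C)(C)Oc2cc1OC | intermediate
12 | allyl (±)-5-hydroxy-7-methoxy-3-(7-methoxy-2,2-dimethyl-2H-chromen-6-yl)-4-oxochromane-3-carboxylate (racemic) | C=CCOC(=O)C1(c2cc3C=CC(C)(C)Oc3cc2OC)COc2cc(OC)cc(O)c2C1=O | intermediate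
13 | (3S)-5-hydroxy-7-methoxy-3-(7-methoxy-2,2-dimethyl-2H-chromen-6-yl)chroman-4-one | COc1cc(O)c2c(c1)OC[C@H](c1cc3c(cc1OC)OC(C)(C)C=C3)C2=O | target

**Step count and risks**

Total step count: 7. Longest linear sequence: 7 steps (1 to 13).

Steps most likely to fail:

1. Step 6. The allyl ester may be too weak an acyl donor for the phenoxide carbon, or ring closure may occur at the carbon para to the phenoxide oxygen and give the regioisomeric ring. The fallback uses known chemistry, sets out from 8 and comes back at 12. Mitsunobu etherification of 8 with commercial 3,5-dimethoxyphenol (PPh3, DIAD, THF) should give diallyl 2-[(3,5-dimethoxyphenoxy)methyl]-2-(7-methoxy-2,2-dimethyl-2H-chromen-6-yl)malonate F1. Monosaponification (1 equiv KOH, THF–water, 0 °C to rt) should give (±)-3-(allyloxy)-2-[(3,5-dimethoxyphenoxy)methyl]-2-(7-methoxy-2,2-dimethyl-2H-chromen-6-yl)-3-oxopropanoic acid F2. Its mixed anhydride with TFAA (CH2Cl2, 0 °C, 2,6-di-tert-butylpyridine as acid scavenger for the chromene) should close ring C by intramolecular Friedel–Crafts acylation; both ortho positions of the symmetric ring are equivalent, so only allyl (±)-5,7-dimethoxy-3-(7-methoxy-2,2-dimethyl-2H-chromen-6-yl)-4-oxochromane-3-carboxylate F3 can form. BCl3 (CH2Cl2, −78 °C) should then remove only the methyl group chelated to the C4 carbonyl and deliver 12.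

2. Step 7. The free, hydrogen-bonded 5-hydroxyl may pass its proton to the enolate oxygen, and ketonisation of the resulting enol outside the chiral pocket would lower the enantiomeric purity; the sense of induction is also assumed. The fallback sets out from 12 and comes back at 13. Non-selective deallylation and decarboxylation (Pd(PPh3)4, morpholine, THF, rt) should give racemic 5-hydroxy-7-methoxy-3-(7-methoxy-2,2-dimethyl-2H-chromen-6-yl)chroman-4-one F4. Asymmetric transfer hydrogenation with dynamic kinetic resolution (RuCl(p-cymene)[(S,S)-TsDPEN], HCO2H/Et3N, EtOAc, rt) should follow: Et3N equilibrates the enantiomers of F4 through the enol and the catalyst reduces the (3S) ketone faster, to give (3S,4S)-cis-7-methoxy-3-(7-methoxy-2,2-dimethyl-2H-chromen-6-yl)chromane-4,5-diol F5. Neutral oxidation of the benzylic alcohol (activated MnO2, CH2Cl2, rt) should give 13 without touching C3.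

3. Step 5. Substitution at the neopentyl carbon may be slow, and retro-aldol loss of formaldehyde from 8 may take over. The fallback sets out from 8 and comes back at 10. The alcohol is first converted (Tf2O, 2,6-lutidine, CH2Cl2, −78 °C) into diallyl 2-(7-methoxy-2,2-dimethyl-2H-chromen-6-yl)-2-{[(trifluoromethylsulfonyl)oxy]methyl}malonate F6. This isolated triflate is then displaced by the preformed mono-caesium phenoxide of 9 (3 equiv 9, Cs2CO3, DMF, 0 °C to rt) to give 10.

**Further compounds**

F1 | step 6 | diallyl 2-[(3,5-dimethoxyphenoxy)methyl]-2-(7-methoxy-2,2-dimethyl-2H-chromen-6-yl)malonate | C=CCOC(=O)C(COc1cc(OC)cc(OC)c1)(C(=O)OCC=C)c1cc2C=CC(C)(C)Oc2cc1OC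
F2 | step 6 | (±)-3-(allyloxy)-2-[(3,5-dimethoxyphenoxy)methyl]-2-(7-methoxy-2,2-dimethyl-2H-chromen-6-yl)-3-oxopropanoic acid | C=CCOC(=O)C(COc1cc(OC)cc(OC)c1)(C(=O)O)c1cc2C=CC(C)(C)Oc2cc1OC
F3 | step 6 | allyl (±)-5,7-dimethoxy-3-(7-methoxy-2,2-dimethyl-2H-chromen-6-yl)-4-oxochromane-3-carboxylate | C=CCOC(=O)C1(c2cc3C=CC(C)(C)Oc3cc2OC)COc2cc(OC)cc(OC)c2C1=O
F4 | step 7 | (±)-5-hydroxy-7-methoxy-3-(7-methoxy-2,2-dimethyl-2H-chromen-6-yl)chroman-4-one | COc1cc(O)c2c(c1)OCC(c1cc3c(cc1OC)OC(C)(C)C=C3)C2=O
F5 | step 7 | (3S,4S)-7-methoxy-3-(7-methoxy-2,2-dimethyl-2H-chromen-6-yl)chromane-4,5-diol | COc1cc(O)c2c(c1)OC[C@H](c1cc3c(cc1OC)OC(C)(C)C=C3)[C@@H]2O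
F6 | step 5 | diallyl 2-(7-methoxy-2,2-dimethyl-2H-chromen-6-yl)-2-{[(trifluoromethylsulfonyl)oxy]methyl}malonate | C=CCOC(=O)C(COS(=O)(=O)C(F)(F)F)(C(=O)OCC=C)c1cc2C=CC(C)(C)Oc2cc1OC
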